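Feature used: on ring A (C4a, C5, C6, C7, C8, C8a) the chain C6-C1'H(propyl)-C2'H2-C3'OOH stands ortho to the C5 oxygen. Acid and O5 can therefore be tied into a temporary six-membered lactone (ring C: O5, C3', C2', C1', C6, C5), which equals an ortho-hydroxy-alpha-propylstyrene plus CO.
Key disconnection: C2'-C3' and O5-C3' are formed and C1' is set in one asymmetric palladium-catalysed cyclocarbonylation of 3,5-dimethoxy-2-(pent-1-en-2-yl)phenol, two steps from 3,5-dimethoxyphenol.
Ring B (O1, C2, C3, C4, C4a, C8a): a tigloyl group is placed at C4a next to the lactone oxygen, then a quinine-catalysed oxa-Michael closure O1-C2 gives the cis-2,3-dimethylchromanone. O5 is blocked by ring C, so only this closure is open.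
C8: the C8-CH2 bond comes from a Negishi coupling with a cyclobutylmethylzinc reagent from (+)-alpha-pinene (ring D, both centres from the chiral pool). A dearomatising prenylation of the C7 phenol then sets the quaternary centre, and hydrolysis of ring C frees the acid and the C5 enol.
Ring order: A bought, C closed (step 3), B closed (step 7), D attached (step 14), A dearomatised (step 17), C opened (step 18).

Key step: step 3

Atom labels in the text are those of the target (O1 to C8a; side chain C1' stereocentre, C2', C3' carboxyl); systematic names of intermediates carry their own locants.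
Assumption: no reliable model predicts which antipode of DIOP (step 3) or of the DACH-phenyl diphosphine (step 17) gives the drawn configuration with these substrates, so the (R,R) forms are written and the equally available (S,S) forms would replace them if a first run shows the opposite sense.

Step 1
Reactants: 1 3,5-dimethoxyphenol; 2 butyryl chloride
Product: 3 1-(2-hydroxy-4,6-dimethoxyphenyl)butan-1-one
Conditions: AlCl3 (3 equiv), CH2Cl2, 0 °C to rt; cold 1 M HCl
Reagents that add atoms: butyryl chloride 2, CCCC(=O)Cl
Why: Friedel-Crafts acylation: the phenol is bound as ArO-AlCl2, the acylium ion should enter at the ortho carbon, which is less crowded than the carbon between the two methoxy groups, and the product is held as a six-membered chelate, so the hydrogen-bonded ketone 3 should dominate and the far more polar para isomer is removed by chromatography.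

Step 2
Reactants: 3 1-(2-hydroxy-4,6-dimethoxyphenyl)butan-1-one
Product: 4 3,5-dimethoxy-2-(pent-1-en-2-yl)phenol
Conditions: MePPh3Br (3.5 equiv), KOt-Bu (3.4 equiv), THF, 0 °C to reflux; aq NH4Cl; Et3N-washed silica
Reagents that add atoms: methyltriphenylphosphonium bromide, C[P+](c1ccccc1)(c1ccccc1)c1ccccc1.[Br-]
Why: Wittig methylenation: one equivalent of ylide is spent on the phenol, and an excess of the small ylide at reflux should still add to the deactivated phenoxide ketone, as is routine for 2-hydroxyaryl ketones, while the basic medium spares the acid-sensitive electron-rich styrene 4.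

Step 3
Reactants: 4 3,5-dimethoxy-2-(pent-1-en-2-yl)phenol; 5 carbon monoxide
Product: 6 (4S)-5,7-dimethoxy-4-propyl-3,4-dihydro-2H-chromen-2-one
Conditions: Pd(OAc)2 (4 mol %), (R,R)-DIOP (8 mol %), CO (35 bar), H2 (7 bar), toluene, 100 °C, autoclave; recrystallisation to raise the enantiomeric purity
Reagents that add atoms: carbon monoxide 5, [C-]#[O+]
Why: Proposed new method: Pd(OAc)2, the diphosphine, CO and H2 should form a hydride complex [(DIOP)Pd-H]+ that adds across C1'=C2' of 4 with hydrogen to the internal carbon C1' and palladium to the terminal carbon C2', CO then inserts into the C2'-Pd bond (new bond C2'-C3'), and the neighbouring phenol oxygen O5 attacks the acyl carbon (new bond O5-C3'), which releases 6 and returns the hydride. The closest known reaction type is the palladium-catalysed cyclocarbonylation of 2-allylphenols to lactones and its asymmetric form on 2-(1-methylvinyl)anilines to 4-methyl-3,4-dihydroquinolin-2-ones, whereas a phenolic alpha-propylstyrene with two ortho substituents has not been shown. Ring C closes by a 6-exo-trig acyl substitution at the palladium-bound acyl carbon. C1' is the only new stereocentre, and its S configuration is set by the chiral pocket of DIOP in the face-selective hydropalladation (or, should that step be reversible, in the CO insertion that follows), with the phenol OH able to hold the alkene near the metal. The step needs anti-Markovnikov regiochemistry, which the substrate secures because the other mode would place palladium on a tertiary benzylic carbon wedged between OH and OMe of a twisted arene and would end in a five-membered lactone with a quaternary centre. Acid-free CO/H2 conditions are chosen because 4 is an acid-sensitive styrene, and H2 serves only to form the hydride.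

Step 4
Reactants: 6 (4S)-5,7-dimethoxy-4-propyl-3,4-dihydro-2H-chromen-2-one
Product: 7 (4S)-5,7-dihydroxy-4-propyl-3,4-dihydro-2H-chromen-2-one
Conditions: BBr3 (4 equiv), CH2Cl2, -78 °C to rt; ice water
Reagents that add atoms: none
Why: Aryl methyl ether cleavage with BBr3: it is run before any alkene or epimerisable centre is present, C1' is not involved, and a lactone that opens on boron recloses to the same compound because the two oxygens ortho to C6 are equivalent in 7.

Step 5
Reactants: 7 (4S)-5,7-dihydroxy-4-propyl-3,4-dihydro-2H-chromen-2-one; 8 tigloyl chloride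
Product: 9 (4S)-5,7-dihydroxy-8-[(2E)-2-methylbut-2-enoyl]-4-propyl-3,4-dihydro-2H-chromen-2-one
Conditions: AlCl3 (4 equiv), CH2Cl2/PhNO2, 0 °C to rt; ice-cold 1 M HCl
Reagents that add atoms: tigloyl chloride 8, C/C=C(\C)C(=O)Cl
Why: Friedel-Crafts acylation, established on 5,7-dihydroxy-4-alkylcoumarins: as in resorcinol the acylium ion should enter at C4a, which is ortho to the C8a hydroxyl, para to the C7 hydroxyl and next to the lactone oxygen O5, rather than at C8 between the two hydroxyls, and binding of the C8a oxygen to aluminium keeps it from adding to the enone before the cold quench.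

Step 6
Reactants: 9 (4S)-5,7-dihydroxy-8-[(2E)-2-methylbut-2-enoyl]-4-propyl-3,4-dihydro-2H-chromen-2-one
Product: 10 (4S)-5-[(tert-butyldimethylsilyl)oxy]-7-hydroxy-8-[(2E)-2-methylbut-2-enoyl]-4-propyl-3,4-dihydro-2H-chromen-2-one
Conditions: TBSCl (1.1 equiv), imidazole (2 equiv), CH2Cl2, 0 °C
Reagents that add atoms: tert-butyldimethylsilyl chloride, CC(C)(C)[Si](C)(C)Cl
Why: Chemoselective silylation: the C8a hydroxyl is tied up in a strong hydrogen bond to the tigloyl carbonyl, so TBSCl should react only at the free C7 hydroxyl, and the short contact with imidazole at 0 °C should not start an unselective ring closure.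

Step 7
Reactants: 10 (4S)-5-[(tert-butyldimethylsilyl)oxy]-7-hydroxy-8-[(2E)-2-methylbut-2-enoyl]-4-propyl-3,4-dihydro-2H-chromen-2-one
Product: 11 (4S,8R,9S)-5-[(tert-butyldimethylsilyl)oxy]-8,9-dimethyl-4-propyl-3,4,8,9-tetrahydro-2H,10H-pyrano[2,3-f]chromene-2,10-dione
Conditions: (-)-quinine (20 mol %), chlorobenzene, 10-15 °C
Reagents that add atoms: none
Why: Cinchona-alkaloid-catalysed intramolecular oxa-Michael addition (6-endo-trig), known for 7-hydroxy-8-tigloylcoumarins: the quinuclidine nitrogen activates the C8a hydroxyl and the catalyst hydroxyl binds the carbonyl, so O1 should add to one face of the (E)-enone (2R) and the enol should be protonated kinetically to the cis isomer (3S), with O5 blocked by ring C and the remote C1' having little say.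

Step 8
Reactants: 11 (4S,8R,9S)-5-[(tert-butyldimethylsilyl)oxy]-8,9-dimethyl-4-propyl-3,4,8,9-tetrahydro-2H,10H-pyrano[2,3-f]chromene-2,10-dione
Product: 12 (4S,8R,9S)-5-[(tert-butyldimethylsilyl)oxy]-6-iodo-8,9-dimethyl-4-propyl-3,4,8,9-tetrahydro-2H,10H-pyrano[2,3-f]chromene-2,10-dione
Conditions: NIS (1.1 equiv), TFA (0.3 equiv), MeCN, 0 °C to rt, dark
Reagents that add atoms: N-iodosuccinimide, O=C1CCC(=O)N1I
Why: Electrophilic aromatic iodination: C8 is the only free ring position and is activated by O7 and O1 (ortho) and O5 (para), and the weakly acidic medium should not enolise C4, so the cis C2/C3 relation is kept.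

Step 9
Reactants: 13 (1R,5R)-(+)-alpha-pinene (high-ee grade)
Product: 14 (1R,5R)-(+)-verbenone
Conditions: CrO3 (5 mol %), t-BuOOH (5 equiv), CH2Cl2, rt
Reagents that add atoms: tert-butyl hydroperoxide, CC(C)(C)OO
Why: Chromium-catalysed allylic oxidation with t-BuOOH: the ring methylene next to the trisubstituted alkene is the only accessible allylic CH2, and the two bridgehead stereocentres, which become those of ring D, are not touched.

Step 10
Reactants: 14 (1R,5R)-(+)-verbenone
Product: 16 (1R,3S)-3-acetyl-2,2-dimethylcyclobutane-1-carboxylic acid, via alpha-keto acid 15 (not isolated)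
Conditions: RuCl3·xH2O (2 mol %), NaIO4 (4.5 equiv), EtOAc/MeCN/H2O, rt
Reagents that add atoms: sodium periodate, [Na+].[O-]I(=O)(=O)=O
Why: Oxidative cleavage with ruthenium tetroxide made in situ: the enone C=C is cut to the methyl ketone and alpha-keto acid 15, which is decarboxylated oxidatively to 16, so exactly one carbon stays on the ring as the later C8-CH2 carbon and the cis relation is inherited from the bicycle.

Step 11
Reactants: 16 (1R,3S)-3-acetyl-2,2-dimethylcyclobutane-1-carboxylic acid
Product: 17 (1R,3R)-2,2-dimethyl-3-(prop-1-en-2-yl)cyclobutane-1-carboxylic acid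
Conditions: MePPh3Br (3 equiv), KOt-Bu (3 equiv), THF, 0 °C to rt; 10% citric acid
Reagents that add atoms: methyltriphenylphosphonium bromide, C[P+](c1ccccc1)(c1ccccc1)c1ccccc1.[Br-]
Why: Wittig methylenation: the acid is carried as its carboxylate, which shields the adjacent ring C-H, the unhindered methyl ketone should be methylenated faster than it is enolised toward the ring, and the cis-1,3 isomer is also the more stable one, so no epimerisation is expected.

Step 12
Reactants: 17 (1R,3R)-2,2-dimethyl-3-(prop-1-en-2-yl)cyclobutane-1-carboxylic acid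
Product: 18 [(1R,3R)-2,2-dimethyl-3-(prop-1-en-2-yl)cyclobutyl]methanol
Conditions: LiAlH4, Et2O, 0 °C to rt; aq NaOH work-up
Reagents that add atoms: none
Why: Hydride reduction of the carboxylic acid with LiAlH4, which leaves the isolated 1,1-disubstituted alkene and both stereocentres untouched.

Step 13
Reactants: 18 [(1R,3R)-2,2-dimethyl-3-(prop-1-en-2-yl)cyclobutyl]methanol
Product: 19 (1R,3R)-1-(iodomethyl)-2,2-dimethyl-3-(prop-1-en-2-yl)cyclobutane
Conditions: PPh3, imidazole, I2, CH2Cl2, 0 °C to rt
Reagents that add atoms: iodine, [I][I]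
Why: Appel-type iodination: iodide displaces the alkoxyphosphonium group by SN2 at the primary carbon, so no cyclobutylcarbinyl cation and no ring expansion should arise.

Step 14
Reactants: 19 (1R,3R)-1-(iodomethyl)-2,2-dimethyl-3-(prop-1-en-2-yl)cyclobutane; 12 (4S,8R,9S)-5-[(tert-butyldimethylsilyl)oxy]-6-iodo-8,9-dimethyl-4-propyl-3,4,8,9-tetrahydro-2H,10H-pyrano[2,3-f]chromene-2,10-dione
Product: 21 (4S,8R,9S)-5-[(tert-butyldimethylsilyl)oxy]-6-{[(1S,3R)-2,2-dimethyl-3-(prop-1-en-2-yl)cyclobutyl]methyl}-8,9-dimethyl-4-propyl-3,4,8,9-tetrahydro-2H,10H-pyrano[2,3-f]chromene-2,10-dione, via cyclobutylmethylzinc iodide 20 (not isolated)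
Conditions: 19 (1.5 equiv), Zn dust, LiCl, THF, 25-30 °C; then 12, Pd(OAc)2 (3 mol %), SPhos (6 mol %), THF, 25 to 50 °C
Reagents that add atoms: none
Why: Negishi sp3-sp2 cross-coupling: LiCl-assisted zinc insertion into the primary iodide should give 20 without ring opening or loss of configuration, a bulky electron-rich biarylphosphine on palladium should take the doubly ortho-oxygenated iodide 12 through oxidative addition and reductive elimination faster than beta-hydride elimination, and ketone, lactone and silyl ether tolerate the organozinc.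

Step 15
Reactants: 21 (4S,8R,9S)-5-[(tert-butyldimethylsilyl)oxy]-6-{[(1S,3R)-2,2-dimethyl-3-(prop-1-en-2-yl)cyclobutyl]methyl}-8,9-dimethyl-4-propyl-3,4,8,9-tetrahydro-2H,10H-pyrano[2,3-f]chromene-2,10-dione
Product: 22 (4S,8R,9S)-6-{[(1S,3R)-2,2-dimethyl-3-(prop-1-en-2-yl)cyclobutyl]methyl}-5-hydroxy-8,9-dimethyl-4-propyl-3,4,8,9-tetrahydro-2H,10H-pyrano[2,3-f]chromene-2,10-dione
Conditions: TBAF (1.1 equiv), AcOH (1.2 equiv), THF, 0 °C
Reagents that add atoms: none
Why: Fluoride-induced desilylation: the aryl silyl ether is cleaved fast at 0 °C, and acetic acid buffers fluoride and phenoxide so that neither C3 epimerisation nor opening of ring C should occur.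

Step 16
Reactants: 23 3-methylbut-2-en-1-ol (prenol)
Product: 24 tert-butyl 3-methylbut-2-en-1-yl carbonate
Conditions: Boc2O (1.2 equiv), Bu4NHSO4 (5 mol %), 30% aq NaOH, CH2Cl2, 0 °C to rt
Reagents that add atoms: di-tert-butyl dicarbonate, CC(C)(C)OC(=O)OC(=O)OC(C)(C)C
Why: Phase-transfer O-acylation of the primary allylic alcohol with Boc2O, chosen because this leaving group later gives only CO2 and non-nucleophilic tert-butanol, which cannot open ring C.

Step 17
Reactants: 22 (4S,8R,9S)-6-{[(1S,3R)-2,2-dimethyl-3-(prop-1-en-2-yl)cyclobutyl]methyl}-5-hydroxy-8,9-dimethyl-4-propyl-3,4,8,9-tetrahydro-2H,10H-pyrano[2,3-f]chromene-2,10-dione; 24 tert-butyl 3-methylbut-2-en-1-yl carbonate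
Product: 25 (4S,6R,8R,9S)-6-{[(1S,3R)-2,2-dimethyl-3-(prop-1-en-2-yl)cyclobutyl]methyl}-8,9-dimethyl-6-(3-methylbut-2-en-1-yl)-4-propyl-3,4,8,9-tetrahydro-2H-pyrano[2,3-f]chromene-2,5,10(6H)-trione
Conditions: 24 (1.5 equiv), Pd2(dba)3·CHCl3 (2.5 mol %), (1R,2R)-N,N'-bis[2-(diphenylphosphanyl)benzoyl]cyclohexane-1,2-diamine (7.5 mol %), degassed toluene, 0 °C to rt
Reagents that add atoms: none
Why: Palladium-catalysed asymmetric allylic dearomatisation (Tsuji-Trost type, known for 1-substituted 2-naphthols and for alkylated phloroglucinol ethers): ionisation of 24 by zerovalent palladium gives the pi-prenyl complex [(ligand)Pd(C5H9)]+ and tert-butoxide, which deprotonates O7-H, O-prenylation is reversible under the catalyst whereas attack of C8 on the unsubstituted allyl terminus is not, C8 is preferred over C6 because C6 carries the branched C1', and the 8R centre should arise from attack on the ring face opposite to the pseudo-axial C1' propyl group and to the two ring B methyl groups, a bias that the chiral ligand is meant to reinforce.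

Step 18
Reactants: 25 (4S,6R,8R,9S)-6-{[(1S,3R)-2,2-dimethyl-3-(prop-1-en-2-yl)cyclobutyl]methyl}-8,9-dimethyl-6-(3-methylbut-2-en-1-yl)-4-propyl-3,4,8,9-tetrahydro-2H-pyrano[2,3-f]chromene-2,5,10(6H)-trione
Product: 26 (3S)-3-[(2R,3S,8R)-8-{[(1S,3R)-2,2-dimethyl-3-(prop-1-en-2-yl)cyclobutyl]methyl}-5-hydroxy-2,3-dimethyl-8-(3-methylbut-2-en-1-yl)-4,7-dioxo-3,4,7,8-tetrahydro-2H-chromen-6-yl]hexanoic acid (CNP0364345.1)
Conditions: LiOH (2.2 equiv), THF/H2O 3:1, 0 °C, short; 0.5 M HCl to pH 3-4
Reagents that add atoms: water (as aqueous LiOH), O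
Why: Lactone hydrolysis: after the dearomatisation ring C is an enol ester of a vinylogous acid and should be opened by hydroxide at 0 °C within a short time, the delocalised C5 enolate so formed lowers the acidity of C3-H so that the cis C2/C3 relation, C8 and C1' are kept, and mild acidification gives the free acid 26.

Compound list
1 | 3,5-dimethoxyphenol | COc1cc(O)cc(OC)c1 | starting material
2 | butyryl chloride | CCCC(=O)Cl | starting material
3 | 1-(2-hydroxy-4,6-dimethoxyphenyl)butan-1-one | CCCC(=O)c1c(O)cc(OC)cc1OC | intermediate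
4 | 3,5-dimethoxy-2-(pent-1-en-2-yl)phenol (key-step precursor) | COc1cc(O)c(C(=C)CCC)c(OC)c1 | intermediate
5 | carbon monoxide | [C-]#[O+] | starting material
6 | (4S)-5,7-dimethoxy-4-propyl-3,4-dihydro-2H-chromen-2-one (key-step product) | COc1cc(OC)c([C@@H](CCC)CC(=O)O2)c2c1 | intermediate
7 | (4S)-5,7-dihydroxy-4-propyl-3,4-dihydro-2H-chromen-2-one | Oc1cc(O)c([C@@H](CCC)CC(=O)O2)c2c1 | intermediate
8 | tigloyl chloride, (E)-2-methylbut-2-enoyl chloride | C/C=C(\C)C(=O)Cl | starting material
9 | (4S)-5,7-dihydroxy-8-[(2E)-2-methylbut-2-enoyl]-4-propyl-3,4-dihydro-2H-chromen-2-one | Oc1cc(O)c([C@@H](CCC)CC(=O)O2)c2c1C(=O)/C(C)=C/C | intermediate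
10 | (4S)-5-[(tert-butyldimethylsilyl)oxy]-7-hydroxy-8-[(2E)-2-methylbut-2-enoyl]-4-propyl-3,4-dihydro-2H-chromen-2-one | Oc1cc(O[Si](C)(C)C(C)(C)C)c([C@@H](CCC)CC(=O)O2)c2c1C(=O)/C(C)=C/C | intermediate
11 | (4S,8R,9S)-5-[(tert-butyldimethylsilyl)oxy]-8,9-dimethyl-4-propyl-3,4,8,9-tetrahydro-2H,10H-pyrano[2,3-f]chromene-2,10-dione (cis-dimethyl) | c1c(O[Si](C)(C)C(C)(C)C)c([C@@H](CCC)CC(=O)O2)c2c3c1O[C@H](C)[C@H](C)C3=O | intermediate
12 | 6-iodo derivative of 11 | Ic1c(O[Si](C)(C)C(C)(C)C)c([C@@H](CCC)CC(=O)O2)c2c3c1O[C@H](C)[C@H](C)C3=O | intermediate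
13 | (1R,5R)-(+)-alpha-pinene | CC1=CC[C@@H]2C[C@H]1C2(C)C | starting material
14 | (1R,5R)-(+)-verbenone | CC1=CC(=O)[C@@H]2C[C@H]1C2(C)C | intermediate
15 | 2-[(1R,3S)-3-acetyl-2,2-dimethylcyclobutyl]-2-oxoacetic acid (not isolated) | CC(=O)[C@H]1C[C@@H](C(=O)C(=O)O)C1(C)C | intermediate
16 | (1R,3S)-3-acetyl-2,2-dimethylcyclobutane-1-carboxylic acid ((+)-cis-pinononic acid) | CC(=O)[C@H]1C[C@@H](C(=O)O)C1(C)C | intermediate
17 | (1R,3R)-2,2-dimethyl-3-(prop-1-en-2-yl)cyclobutane-1-carboxylic acid | C=C(C)[C@H]1C[C@@H](C(=O)O)C1(C)C | intermediate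
18 | [(1R,3R)-2,2-dimethyl-3-(prop-1-en-2-yl)cyclobutyl]methanol | C=C(C)[C@H]1C[C@@H](CO)C1(C)C | intermediate
19 | (1R,3R)-1-(iodomethyl)-2,2-dimethyl-3-(prop-1-en-2-yl)cyclobutane | C=C(C)[C@H]1C[C@@H](CI)C1(C)C | intermediate
20 | {[(1R,3R)-2,2-dimethyl-3-(prop-1-en-2-yl)cyclobutyl]methyl}zinc iodide (not isolated) | C=C(C)[C@H]1C[C@@H](C[Zn]I)C1(C)C | intermediate
21 | Negishi product, C7 silyl ether | C=C(C)[C@H]1C[C@@H](Cc2c(O[Si](C)(C)C(C)(C)C)c([C@@H](CCC)CC(=O)O3)c3c4c2O[C@H](C)[C@H](C)C4=O)C1(C)C | intermediate
22 | C7 phenol | C=C(C)[C@H]1C[C@@H](Cc2c(O)c([C@@H](CCC)CC(=O)O3)c3c4c2O[C@H](C)[C@H](C)C4=O)C1(C)C | intermediate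
23 | 3-methylbut-2-en-1-ol (prenol) | CC(C)=CCO | starting material
24 | tert-butyl 3-methylbut-2-en-1-yl carbonate | CC(C)=CCOC(=O)OC(C)(C)C | intermediate
25 | dearomatised lactone (8R) | C=C(C)[C@H]1C[C@@H](C[C@@]2(CC=C(C)C)C(=O)C([C@@H](CCC)CC(=O)O3)=C3C4=C2O[C@H](C)[C@H](C)C4=O)C1(C)C | intermediate
26 | CNP0364345.1 | C=C(C)[C@H]1C[C@@H](C[C@@]2(CC=C(C)C)C(=O)C([C@@H](CCC)CC(=O)O)=C(O)C3=C2O[C@H](C)[C@H](C)C3=O)C1(C)C | target

Total step count: 18. Longest linear sequence: 12 steps (1-8, 14, 15, 17, 18).

Three steps most likely to fail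

1. Step 3.
- What may go wrong: weak face discrimination in the hydropalladation, or its reversal before CO insertion. Markovnikov addition followed by beta-hydride elimination may move the double bond into the propyl chain. Plain hydrogenation of the alkene or slow turnover with the twisted, crowded styrene are also possible.
- Fallback (known chemistry, sets out from 1, comes back at 6): Pechmann condensation of 1 with ethyl 3-oxohexanoate (MeSO3H, rt to 50 °C) gives 5,7-dimethoxy-4-propylcoumarin F1. Asymmetric conjugate reduction of its C3=C4 bond with copper hydride (Cu(OAc)2, DTBM-SEGPHOS in the antipode that gives 4S, (EtO)2MeSiH, t-BuOH, toluene) then sets C1' and gives 6. The carboxyl carbon then comes from the keto ester instead of CO.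

2. Step 17.
- What may go wrong: lasting O-prenylation or no reaction, because the single acyl-stabilised phenoxide is a weak carbon nucleophile. Attack through the substituted allyl terminus and poor facial selectivity at C8 are the other risks.
- Fallback (sets out from 22, comes back at 26): ring C is given up before the dearomatisation, so that a true acylphloroglucinol-type diphenol is alkylated. Methanolysis of 22 (MeOH, cat. DMAP, rt) gives the methyl ester with free C5 and C7 hydroxyls F2.
- Classical alkylative dearomatisation of its dianion (LiHMDS, 2.0 equiv, THF, -78 °C, then prenyl bromide, to 0 °C) gives the C8-prenylated methyl ester F3. The C8 configuration is then secured by chromatographic separation.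
- Neutral ester cleavage (Me3SnOH, 1,2-dichloroethane, 60 °C) gives 26.

3. Step 5.
- What may go wrong: migration of the lactone to O7 through Lewis-acid opening and reclosure, acylation at C8, or early unselective closure of ring B during reaction or quench.
- Fallback (sets out from 6, comes back at 10): the acyl group is brought in while both phenols are still methyl ethers, which fixes the lactone and leaves C4a as the less hindered position. Propionyl chloride and SnCl4 (CH2Cl2, 0 °C) give the 8-propanoyl dimethyl ether F4.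
- BBr3 gives the 8-propanoyl diol F5, and TBSCl/imidazole gives its C7 silyl ether F6.
- Soft enolisation (TiCl4, i-Pr2NEt, CH2Cl2, -78 °C) and acetaldehyde give the aldol F7. Its two new centres are of no consequence, because MsCl/Et3N removes them by E1cB elimination to the (E)-enone 10.

Further compounds
F1 | step 3 | 5,7-dimethoxy-4-propyl-2H-chromen-2-one | CCCc1cc(=O)oc2cc(OC)cc(OC)c12
F2 | step 17 | methyl (3S)-3-[(2R,3S)-8-{[(1S,3R)-2,2-dimethyl-3-(prop-1-en-2-yl)cyclobutyl]methyl}-5,7-dihydroxy-2,3-dimethyl-4-oxo-3,4-dihydro-2H-chromen-6-yl]hexanoate | C=C(C)[C@H]1C[C@@H](Cc2c(O)c([C@@H](CCC)CC(=O)OC)c(O)c3c2O[C@H](C)[C@H](C)C3=O)C1(C)C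
F3 | step 17 | methyl ester of 26 | C=C(C)[C@H]1C[C@@H](C[C@@]2(CC=C(C)C)C(=O)C([C@@H](CCC)CC(=O)OC)=C(O)C3=C2O[C@H](C)[C@H](C)C3=O)C1(C)C
F4 | step 5 | (4S)-5,7-dimethoxy-8-propanoyl-4-propyl-3,4-dihydro-2H-chromen-2-one | COc1cc(OC)c([C@@H](CCC)CC(=O)O2)c2c1C(=O)CC
F5 | step 5 | (4S)-5,7-dihydroxy-8-propanoyl-4-propyl-3,4-dihydro-2H-chromen-2-one | Oc1cc(O)c([C@@H](CCC)CC(=O)O2)c2c1C(=O)CC
F6 | step 5 | (4S)-5-[(tert-butyldimethylsilyl)oxy]-7-hydroxy-8-propanoyl-4-propyl-3,4-dihydro-2H-chromen-2-one | Oc1cc(O[Si](C)(C)C(C)(C)C)c([C@@H](CCC)CC(=O)O2)c2c1C(=O)CC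
F7 | step 5 | (4S)-5-[(tert-butyldimethylsilyl)oxy]-7-hydroxy-8-(3-hydroxy-2-methylbutanoyl)-4-propyl-3,4-dihydro-2H-chromen-2-one (mixture at the two new centres) | Oc1cc(O[Si](C)(C)C(C)(C)C)c([C@@H](CCC)CC(=O)O2)c2c1C(=O)C(C)C(C)O
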